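**Retrosynthetic overview**

1. The target is the (7R,8R)-threo 8-O-4′ neolignan acetate (C7 = benzylic acetoxy carbon, C8 = aryloxy carbon, C9 = methyl). The acetate comes from alcohol 15, and the C9 methyl from a C9 acyl group via CH2OH and CH2OTs.
2. Key disconnection C7–C8: an auxiliary-controlled boron glycolate syn-aldol joins veratraldehyde (C7) to the Z-boron enolate of an (aryloxy)acetyl oxazolidinone (C8–C9). This one operation makes the only C–C bond between the two halves and sets both stereocentres.
3. Enabling feature: C8 carries the ether oxygen of the 2-methoxy-4-propenylphenoxy ring and C7 the benzylic oxygen on the 3,4-dimethoxyphenyl ring. Raising C9 to the acyl level therefore makes C8 the α-carbon of an α-oxy enolate and C7 an aldehyde carbon.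
4. The imide comes from (Z)-isoeugenol, bromoacetic acid and (S)-4-benzyloxazolidinone; the Z-propenyl group comes from a stereoretentive Suzuki coupling.
5. No ring is formed: both benzene rings are bought, and the oxazolidinone ring is a temporary auxiliary removed in step 5.

Key step: step 4

Assumption: the SMILES is read as the (7R,8R)-threo isomer, and (Z)-prop-1-en-1-ylboronic acid is taken as a catalogue compound.

**Route**

Step 1
Reactants: 1 4-bromo-2-methoxyphenol; 2 (Z)-prop-1-en-1-ylboronic acid
Product: 3 2-methoxy-4-[(1Z)-prop-1-en-1-yl]phenol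
Conditions: Pd(OAc)2 (2 mol%), SPhos (4 mol%), K2CO3, dioxane/H2O, 70 °C, argon
Reagents that add atoms: none
Why: Suzuki–Miyaura cross-coupling, in which transmetalation and reductive elimination proceed with retention at the alkenyl carbon, so the Z geometry of 2 should be carried into 3 and the free phenol is tolerated under aqueous carbonate.

Step 2
Reactants: 3 2-methoxy-4-[(1Z)-prop-1-en-1-yl]phenol; 4 bromoacetic acid
Product: 5 {2-methoxy-4-[(1Z)-prop-1-en-1-yl]phenoxy}acetic acid
Conditions: NaOH (aq), 80 °C, argon; then cold 1 M HCl to pH 2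
Reagents that add atoms: none
Why: Williamson ether synthesis, in which the phenoxide displaces bromide from the bromoacetate by SN2 while the Z-propenyl group is inert to aqueous hydroxide.

Step 3
Reactants: 5 {2-methoxy-4-[(1Z)-prop-1-en-1-yl]phenoxy}acetic acid; 6 (4S)-4-benzyl-1,3-oxazolidin-2-one
Product: 8 (4S)-4-benzyl-3-({2-methoxy-4-[(1Z)-prop-1-en-1-yl]phenoxy}acetyl)-1,3-oxazolidin-2-one, via mixed pivalic anhydride 7 (not isolated)
Conditions: PivCl, Et3N, THF, −20 °C; then 6, LiCl, −20 °C → rt
Reagents that add atoms: none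
Why: N-acylation of the oxazolidinone through a mixed pivalic anhydride, in which the hindered pivaloyl carbonyl steers the lithium-activated oxazolidinone onto the aryloxyacetyl carbonyl and no strong acid that could isomerise the electron-rich styrene is present.

Step 4
Reactants: 8 (4S)-4-benzyl-3-({2-methoxy-4-[(1Z)-prop-1-en-1-yl]phenoxy}acetyl)-1,3-oxazolidin-2-one; 9 3,4-dimethoxybenzaldehyde
Product: 12 (4S)-4-benzyl-3-[(2S,3R)-3-(3,4-dimethoxyphenyl)-3-hydroxy-2-{2-methoxy-4-[(1Z)-prop-1-en-1-yl]phenoxy}propanoyl]-1,3-oxazolidin-2-one, via dibutylboron Z-enolate 10 (not isolated), via dibutylboron aldolate 11 (not isolated)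
Conditions: Bu2BOTf (1.2 equiv), Et3N (1.4 equiv), CH2Cl2, −78 → 0 °C; then 9, −78 → 0 °C; pH 7 buffer, MeOH, 30% H2O2, 0 °C
Reagents that add atoms: none
Why: Evans boron syn-aldol reaction of a glycolate-type imide, with alkoxy- and aryloxyacetyl oxazolidinones plus aromatic aldehydes as the closest known case: Bu2BOTf/Et3N should enolise 8 to the Z(O)-boron enolate 10 (aryloxy group cis to OB), which adds to boron-bound veratraldehyde through a closed Zimmerman–Traxler chair with the 3,4-dimethoxyphenyl group equatorial, giving the 7,8-syn (threo) relationship. No ring is closed in the product; the six-membered boron-bridged chair exists only in the transition state and in aldolate 11. C8 is controlled by the auxiliary: the oxazolidinone C=O turns away from the enolate C–O (dipole minimisation, boron has no free site to chelate it) and the (4S)-benzyl group blocks one enolate face, so the aldehyde is taken up on the other face to give the (2S) centre of 12, which becomes 8R once C9 is a methyl group; C7 (3R in 12, 7R in the target) follows from the chair and hence from the Z-enolate geometry. The step needs Z-selective enolisation, facial selectivity and cross- rather than self-addition; these are secured by the dialkylboron triflate/amine pair on an α-oxy imide, by the benzyl stereocentre and by the non-enolisable aldehyde, respectively. The Z-propenyl group, the aryl ethers and the imide should survive the −78 to 0 °C conditions and the buffered peroxide work-up that cleaves the B–O bond of 11.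

Step 5
Reactants: 12 (4S)-4-benzyl-3-[(2S,3R)-3-(3,4-dimethoxyphenyl)-3-hydroxy-2-{2-methoxy-4-[(1Z)-prop-1-en-1-yl]phenoxy}propanoyl]-1,3-oxazolidin-2-one
Product: 13 (1R,2R)-1-(3,4-dimethoxyphenyl)-2-{2-methoxy-4-[(1Z)-prop-1-en-1-yl]phenoxy}propane-1,3-diol
Conditions: LiBH4, MeOH (1 equiv), THF, 0 °C; aqueous work-up
Reagents that add atoms: none
Why: Reductive cleavage of the N-acyloxazolidinone with lithium borohydride, in which hydride attacks the exocyclic imide carbonyl and the aldehyde formed is reduced on, releasing the auxiliary without enolisation at C8 and without touching the alkene.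

Step 6
Reactants: 13 (1R,2R)-1-(3,4-dimethoxyphenyl)-2-{2-methoxy-4-[(1Z)-prop-1-en-1-yl]phenoxy}propane-1,3-diol
Product: 14 (2R,3R)-3-(3,4-dimethoxyphenyl)-3-hydroxy-2-{2-methoxy-4-[(1Z)-prop-1-en-1-yl]phenoxy}propyl 4-methylbenzenesulfonate
Conditions: TsCl (1.05 equiv), Et3N, DMAP (cat.), CH2Cl2, −10 → 0 °C
Reagents that add atoms: p-toluenesulfonyl chloride, Cc1ccc(S(=O)(=O)Cl)cc1
Why: Selective O-sulfonylation, in which the unhindered primary hydroxyl should react with limiting TsCl much faster than the secondary benzylic hydroxyl next to a branched carbon.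

Step 7
Reactants: 14 (2R,3R)-3-(3,4-dimethoxyphenyl)-3-hydroxy-2-{2-methoxy-4-[(1Z)-prop-1-en-1-yl]phenoxy}propyl 4-methylbenzenesulfonate
Product: 15 (1R,2R)-1-(3,4-dimethoxyphenyl)-2-{2-methoxy-4-[(1Z)-prop-1-en-1-yl]phenoxy}propan-1-ol
Conditions: LiEt3BH (3 equiv), THF, 0 °C → rt
Reagents that add atoms: none
Why: SN2 hydride displacement of a primary tosylate by lithium triethylborohydride (Super-Hydride) turns the C9 carbinol into the methyl group, with neither stereocentre involved and the styrene inert to nucleophilic hydride.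

Step 8
Reactants: 15 (1R,2R)-1-(3,4-dimethoxyphenyl)-2-{2-methoxy-4-[(1Z)-prop-1-en-1-yl]phenoxy}propan-1-ol
Product: 16 Ligraminol C, (1R,2R)-1-(3,4-dimethoxyphenyl)-2-{2-methoxy-4-[(1Z)-prop-1-en-1-yl]phenoxy}propyl acetate
Conditions: Ac2O, pyridine, DMAP (cat.), CH2Cl2, 0 °C → rt
Reagents that add atoms: acetic anhydride, CC(=O)OC(C)=O
Why: DMAP-catalysed O-acylation (nucleophilic acyl-transfer catalysis) of the secondary benzylic alcohol, in which the C7–O bond is not broken and the configuration is therefore retained.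

**Compound list**

1 | 4-bromo-2-methoxyphenol | COc1cc(Br)ccc1O | starting material
2 | (Z)-prop-1-en-1-ylboronic acid | C/C=C\B(O)O | starting material
3 | 2-methoxy-4-[(1Z)-prop-1-en-1-yl]phenol ((Z)-isoeugenol) | C/C=C\c1ccc(O)c(OC)c1 | intermediate
4 | bromoacetic acid | OC(=O)CBr | starting material
5 | {2-methoxy-4-[(1Z)-prop-1-en-1-yl]phenoxy}acetic acid | C/C=C\c1ccc(OCC(=O)O)c(OC)c1 | intermediate
6 | (4S)-4-benzyl-1,3-oxazolidin-2-one | O=C1N[C@@H](Cc2ccccc2)CO1 | starting material
7 | {2-methoxy-4-[(1Z)-prop-1-en-1-yl]phenoxy}acetic pivalic anhydride | C/C=C\c1ccc(OCC(=O)OC(=O)C(C)(C)C)c(OC)c1 | intermediate (not isolated)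
8 | (4S)-4-benzyl-3-({2-methoxy-4-[(1Z)-prop-1-en-1-yl]phenoxy}acetyl)-1,3-oxazolidin-2-one | C/C=C\c1ccc(OCC(=O)N2[C@@H](Cc3ccccc3)COC2=O)c(OC)c1 | intermediate
9 | 3,4-dimethoxybenzaldehyde (veratraldehyde) | COc1ccc(C=O)cc1OC | starting material
10 | dibutylboron Z(O)-enolate of 8 | C/C=C\c1ccc(O/C=C(\OB(CCCC)CCCC)N2[C@@H](Cc3ccccc3)COC2=O)c(OC)c1 | intermediate (not isolated)
11 | O-dibutylboryl aldolate of 12 | C/C=C\c1ccc(O[C@H](C(=O)N3[C@@H](Cc4ccccc4)COC3=O)[C@H](OB(CCCC)CCCC)c2ccc(OC)c(OC)c2)c(OC)c1 | intermediate (not isolated)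
12 | (4S)-4-benzyl-3-[(2S,3R)-3-(3,4-dimethoxyphenyl)-3-hydroxy-2-{2-methoxy-4-[(1Z)-prop-1-en-1-yl]phenoxy}propanoyl]-1,3-oxazolidin-2-one | C/C=C\c1ccc(O[C@H](C(=O)N3[C@@H](Cc4ccccc4)COC3=O)[C@H](O)c2ccc(OC)c(OC)c2)c(OC)c1 | intermediate
13 | (1R,2R)-1-(3,4-dimethoxyphenyl)-2-{2-methoxy-4-[(1Z)-prop-1-en-1-yl]phenoxy}propane-1,3-diol | C/C=C\c1ccc(O[C@H](CO)[C@H](O)c2ccc(OC)c(OC)c2)c(OC)c1 | intermediate
14 | (2R,3R)-3-(3,4-dimethoxyphenyl)-3-hydroxy-2-{2-methoxy-4-[(1Z)-prop-1-en-1-yl]phenoxy}propyl 4-methylbenzenesulfonate | C/C=C\c1ccc(O[C@H](COS(=O)(=O)c3ccc(C)cc3)[C@H](O)c2ccc(OC)c(OC)c2)c(OC)c1 | intermediate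
15 | (1R,2R)-1-(3,4-dimethoxyphenyl)-2-{2-methoxy-4-[(1Z)-prop-1-en-1-yl]phenoxy}propan-1-ol | C/C=C\c1ccc(O[C@H](C)[C@H](O)c2ccc(OC)c(OC)c2)c(OC)c1 | intermediate
16 | Ligraminol C, (1R,2R)-1-(3,4-dimethoxyphenyl)-2-{2-methoxy-4-[(1Z)-prop-1-en-1-yl]phenoxy}propyl acetate | C/C=C\c1ccc(O[C@H](C)[C@H](OC(C)=O)c2ccc(OC)c(OC)c2)c(OC)c1 | target

**Step count and risks**

Total step count: 8. Longest linear sequence: 8 steps (1 → 16).

Steps most likely to fail:

1. Step 4 (key aldol). The electron-rich aldehyde may add sluggishly, the aldolate may revert by retro-aldol on work-up, or facial selectivity may erode if the aryl ether oxygens compete for boron. Fallback, setting out from acid 5: esterification (MeI, K2CO3, DMF) would give methyl {2-methoxy-4-[(1Z)-prop-1-en-1-yl]phenoxy}acetate F1. C-acylation of its lithium enolate (LiHMDS, 2.1 equiv, THF, −78 °C) with 3,4-dimethoxybenzoyl chloride would forge the same C7–C8 bond and give the racemic, configurationally labile β-keto ester methyl 3-(3,4-dimethoxyphenyl)-2-{2-methoxy-4-[(1Z)-prop-1-en-1-yl]phenoxy}-3-oxopropanoate F2. Noyori-type asymmetric transfer hydrogenation with dynamic kinetic resolution (RuCl[(S,S)-TsDPEN](p-cymene), HCO2H/Et3N) should then set both centres and give the syn ester methyl (2S,3R)-3-(3,4-dimethoxyphenyl)-3-hydroxy-2-{2-methoxy-4-[(1Z)-prop-1-en-1-yl]phenoxy}propanoate F3. The (S,S) catalyst is chosen by analogy with aryl ketone reductions, and the catalyst enantiomer would be switched if the opposite carbinol resulted. LiBH4 reduction of F3 comes back to the route at diol 13.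

2. Step 7 (hydride displacement). The neighbouring alkoxide formed under the basic hydride may displace the tosylate intramolecularly (oxetane formation), or S–O cleavage may return the diol. Fallback, setting out from tosylate 14: acetylation first (Ac2O, pyridine, DMAP) would give (1R,2R)-1-(3,4-dimethoxyphenyl)-2-{2-methoxy-4-[(1Z)-prop-1-en-1-yl]phenoxy}-3-[(4-methylbenzenesulfonyl)oxy]propyl acetate F4, in which no alkoxide can form. Reduction with NaBH4 in DMSO (cat. NaI, 60 °C), a neutral SN2 hydride source that spares acetates, should then come back to the route directly at target 16.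

3. Step 1 (Suzuki coupling). Partial Z→E isomerisation through Pd–H addition/elimination would give a geometric mixture that cannot be corrected later. Fallback, setting out from bromide 1: copper-free Sonogashira coupling with propyne (PdCl2(MeCN)2, XPhos, Cs2CO3, MeCN) would give 2-methoxy-4-(prop-1-yn-1-yl)phenol F5. Lindlar semihydrogenation (H2, Pd/CaCO3–Pb, quinoline) should set the Z geometry by syn addition and come back to the route at phenol 3.

**Further compounds**

F1 | step 4 | methyl {2-methoxy-4-[(1Z)-prop-1-en-1-yl]phenoxy}acetate | C/C=C\c1ccc(OCC(=O)OC)c(OC)c1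
F2 | step 4 | methyl 3-(3,4-dimethoxyphenyl)-2-{2-methoxy-4-[(1Z)-prop-1-en-1-yl]phenoxy}-3-oxopropanoate (racemic) | C/C=C\c1ccc(OC(C(=O)OC)C(=O)c2ccc(OC)c(OC)c2)c(OC)c1
F3 | step 4 | methyl (2S,3R)-3-(3,4-dimethoxyphenyl)-3-hydroxy-2-{2-methoxy-4-[(1Z)-prop-1-en-1-yl]phenoxy}propanoate | C/C=C\c1ccc(O[C@H](C(=O)OC)[C@H](O)c2ccc(OC)c(OC)c2)c(OC)c1
F4 | step 7 | (1R,2R)-1-(3,4-dimethoxyphenyl)-2-{2-methoxy-4-[(1Z)-prop-1-en-1-yl]phenoxy}-3-[(4-methylbenzenesulfonyl)oxy]propyl acetate | C/C=C\c1ccc(O[C@H](COS(=O)(=O)c3ccc(C)cc3)[C@H](OC(C)=O)c2ccc(OC)c(OC)c2)c(OC)c1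
F5 | step 1 | 2-methoxy-4-(prop-1-yn-1-yl)phenol | CC#Cc1ccc(O)c(OC)c1
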